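**Retrosynthetic overview**
1. Target 19 ⇒ oxidation of the C2'-OH of hydroxy ester 18 ⇒ MOM removal and senecioylation from the syn-diol mono-MOM ether 14 ⇒ alkene hydrogenation from 13.
2. Key disconnection C1'–C2': asymmetric γ-alkoxyallylation of 7-methoxy-8-formylcoumarin 4 with a Brown (Z)-γ-(MOM-oxy)-β-methylallyl-B(Ipc)2 reagent made from methallyl MOM ether 7; this sets C1'.
3. Aldehyde 4 ⇒ umbelliferone 1 by Duff formylation and O-methylation.
4. No ring is formed: the coumarin bicycle is carried intact from umbelliferone.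

Assumption: C1' = stereocentre, C2' = ketone carbon, C3' = isopropyl CH; group-delivering reagents (HMTA, MeI, MOMCl) are given with SMILES on the "Reagents that add atoms" line and are not numbered.

**Step 1**
Reactants: 1 umbelliferone (7-hydroxy-2H-chromen-2-one)
Product: 3 7-hydroxy-2-oxo-2H-chromene-8-carbaldehyde, via aldimine 2 (not isolated)
Conditions: (CH2)6N4, CF3CO2H, reflux; then H2O, 60 °C
Reagents that add atoms: hexamethylenetetramine C1N2CN3CN1CN(C2)C3; water O
Why: Duff ortho-formylation, in which the 7-OH directs the HMTA-derived iminium electrophile to the more nucleophilic C8 and the resulting imine is hydrolysed in the same pot (no stereocentre).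

**Step 2**
Reactants: 3 7-hydroxy-2-oxo-2H-chromene-8-carbaldehyde
Product: 4 7-methoxy-2-oxo-2H-chromene-8-carbaldehyde
Conditions: MeI, K2CO3, acetone, reflux
Reagents that add atoms: iodomethane CI
Why: Williamson O-methylation (SN2) of the phenoxide, to which the aldehyde and the lactone are inert.

**Step 3**
Reactants: 5 2-methylprop-2-en-1-ol (methallyl alcohol)
Product: 7 3-(methoxymethoxy)-2-methylprop-1-ene, via sodium alkoxide 6 (not isolated)
Conditions: NaH, THF, 0 °C; then MOMCl, 0 °C → rt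
Reagents that add atoms: chloromethyl methyl ether COCCl
Why: Williamson-type alkylation of the alkoxide with MOMCl gives the allylic acetal ether needed for oxygen-directed α-lithiation.

**Step 4**
Reactants: 7 3-(methoxymethoxy)-2-methylprop-1-ene; 8 (−)-B-methoxydiisopinocampheylborane; 4 7-methoxy-2-oxo-2H-chromene-8-carbaldehyde
Product: 13 8-[(1R,2R)-1-hydroxy-2-(methoxymethoxy)-3-methylbut-3-en-1-yl]-7-methoxy-2H-chromen-2-one, via allyllithium 9 (not isolated), via borate complex 10 (not isolated), via allylborane 11 (not isolated), via borinate ester 12 (not isolated)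
Conditions: 7, s-BuLi, THF, −78 °C; 8, −78 °C; BF3·OEt2, −78 °C; 4, −78 → −20 °C; HOCH2CH2NH2, Et2O, rt
Reagents that add atoms: none
Why: Brown asymmetric γ-alkoxyallylboration (carbonyl allylation) through a chair Zimmerman–Traxler transition state, in which the (+)-α-pinene-derived Ipc groups send the allyl unit to the Si face of the aldehyde and so set C1' as R, while the Z reagent gives the 1,2-syn (2R) ether whose configuration is erased later and the non-oxidative ethanolamine work-up spares the coumarin.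

**Step 5**
Reactants: 13 8-[(1R,2R)-1-hydroxy-2-(methoxymethoxy)-3-methylbut-3-en-1-yl]-7-methoxy-2H-chromen-2-one
Product: 14 8-[(1R,2R)-1-hydroxy-2-(methoxymethoxy)-3-methylbutyl]-7-methoxy-2H-chromen-2-one
Conditions: H2 (1 atm), RhCl(PPh3)3 (10 mol %), PhH–EtOH 1:1, rt
Reagents that add atoms: none
Why: Homogeneous hydrogenation with Wilkinson's catalyst reduces the unhindered 1,1-disubstituted alkene much faster than the conjugated coumarin C3=C4 bond and does not hydrogenolyse the benzylic C–O bond, so both stereocentres are untouched.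

**Step 6**
Reactants: 14 8-[(1R,2R)-1-hydroxy-2-(methoxymethoxy)-3-methylbutyl]-7-methoxy-2H-chromen-2-one; 15 3-methylbut-2-enoyl chloride (senecioyl chloride)
Product: 16 (1R,2R)-1-(7-methoxy-2-oxo-2H-chromen-8-yl)-2-(methoxymethoxy)-3-methylbutyl 3-methylbut-2-enoate
Conditions: pyridine, DMAP (0.2 equiv), CH2Cl2, 0 °C → rt
Reagents that add atoms: none
Why: DMAP-catalysed O-acylation of the only free hydroxyl proceeds with retention at C1', and pyridine instead of Et3N limits vinylketene formation and deconjugation of the senecioyl group.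

**Step 7**
Reactants: 16 (1R,2R)-1-(7-methoxy-2-oxo-2H-chromen-8-yl)-2-(methoxymethoxy)-3-methylbutyl 3-methylbut-2-enoate
Product: 18 (1R,2R)-2-hydroxy-1-(7-methoxy-2-oxo-2H-chromen-8-yl)-3-methylbutyl 3-methylbut-2-enoate, via bromomethyl ether 17 (not isolated)
Conditions: Me2BBr, CH2Cl2, −78 °C; then aq. NaHCO3–THF, 0 °C
Reagents that add atoms: none
Why: Guindon acetal cleavage, in which Me2BBr converts the MOM ether into a bromomethyl ether that is hydrolysed on bicarbonate work-up, at a temperature where both esters and the aryl methyl ether are inert and 1,2-acyl migration should not occur.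

**Step 8**
Reactants: 18 (1R,2R)-2-hydroxy-1-(7-methoxy-2-oxo-2H-chromen-8-yl)-3-methylbutyl 3-methylbut-2-enoate
Product: 19 (1R)-1-(7-methoxy-2-oxo-2H-chromen-8-yl)-3-methyl-2-oxobutyl 3-methylbut-2-enoate
Conditions: Dess–Martin periodinane, CH2Cl2, 0 °C → rt
Reagents that add atoms: none
Why: Dess–Martin oxidation of the secondary alcohol under neutral, non-enolising conditions gives the ketone without epimerising the adjacent benzylic acyloxy centre (R), and the C2' configuration is erased as planned.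

**Compound list**
1 | umbelliferone (7-hydroxy-2H-chromen-2-one) | O=c1ccc2ccc(O)cc2o1 | starting material
2 | 7-hydroxy-8-(iminomethyl)-2H-chromen-2-one (Duff aldimine, drawn as the parent NH imine; present in the acid as iminium salts) | N=Cc1c(O)ccc2ccc(=O)oc12 | intermediate
3 | 7-hydroxy-2-oxo-2H-chromene-8-carbaldehyde | O=Cc1c(O)ccc2ccc(=O)oc12 | intermediate
4 | 7-methoxy-2-oxo-2H-chromene-8-carbaldehyde | COc1ccc2ccc(=O)oc2c1C=O | intermediate
5 | 2-methylprop-2-en-1-ol (methallyl alcohol) | C=C(C)CO | starting material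
6 | sodium 2-methylprop-2-en-1-olate | [Na+].[O-]CC(C)=C | intermediate
7 | 3-(methoxymethoxy)-2-methylprop-1-ene | COCOCC(C)=C | intermediate
8 | (−)-B-methoxydiisopinocampheylborane, (−)-Ipc2BOMe, Ipc groups from (+)-α-pinene | COB([C@@H]1C[C@@H]2C[C@H]([C@H]1C)C2(C)C)[C@@H]1C[C@@H]2C[C@H]([C@H]1C)C2(C)C | starting material
9 | [(Z)-3-(methoxymethoxy)-2-methylallyl]lithium | [Li+].[CH2-]/C(C)=C\OCOC | intermediate
10 | lithium [(Z)-3-(methoxymethoxy)-2-methylallyl](methoxy)diisopinocampheylborate | [Li+].CO[B-](C/C(C)=C\OCOC)([C@@H]1C[C@@H]2C[C@H]([C@H]1C)C2(C)C)[C@@H]1C[C@@H]2C[C@H]([C@H]1C)C2(C)C | intermediate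
11 | [(Z)-3-(methoxymethoxy)-2-methylallyl]diisopinocampheylborane | COCO/C=C(C)\CB([C@@H]1C[C@@H]2C[C@H]([C@H]1C)C2(C)C)[C@@H]1C[C@@H]2C[C@H]([C@H]1C)C2(C)C | intermediate
12 | O-diisopinocampheylboryl (borinate) ester of 13, (1R,2R) | COc1ccc2ccc(=O)oc2c1[C@@H](OB([C@@H]3C[C@@H]4C[C@H]([C@H]3C)C4(C)C)[C@@H]3C[C@@H]4C[C@H]([C@H]3C)C4(C)C)[C@H](OCOC)C(C)=C | intermediate
13 | 8-[(1R,2R)-1-hydroxy-2-(methoxymethoxy)-3-methylbut-3-en-1-yl]-7-methoxy-2H-chromen-2-one | COc1ccc2ccc(=O)oc2c1[C@@H](O)[C@H](OCOC)C(C)=C | intermediate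
14 | 8-[(1R,2R)-1-hydroxy-2-(methoxymethoxy)-3-methylbutyl]-7-methoxy-2H-chromen-2-one | COc1ccc2ccc(=O)oc2c1[C@@H](O)[C@H](OCOC)C(C)C | intermediate
15 | 3-methylbut-2-enoyl chloride (senecioyl chloride) | CC(C)=CC(Cl)=O | starting material
16 | (1R,2R)-1-(7-methoxy-2-oxo-2H-chromen-8-yl)-2-(methoxymethoxy)-3-methylbutyl 3-methylbut-2-enoate | COc1ccc2ccc(=O)oc2c1[C@@H](OC(=O)C=C(C)C)[C@H](OCOC)C(C)C | intermediate
17 | (1R,2R)-2-(bromomethoxy)-1-(7-methoxy-2-oxo-2H-chromen-8-yl)-3-methylbutyl 3-methylbut-2-enoate | COc1ccc2ccc(=O)oc2c1[C@@H](OC(=O)C=C(C)C)[C@H](OCBr)C(C)C | intermediate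
18 | (1R,2R)-2-hydroxy-1-(7-methoxy-2-oxo-2H-chromen-8-yl)-3-methylbutyl 3-methylbut-2-enoate | COc1ccc2ccc(=O)oc2c1[C@@H](OC(=O)C=C(C)C)[C@H](O)C(C)C | intermediate
19 | (1R)-1-(7-methoxy-2-oxo-2H-chromen-8-yl)-3-methyl-2-oxobutyl 3-methylbut-2-enoate | COc1ccc2ccc(=O)oc2c1[C@@H](OC(=O)C=C(C)C)C(=O)C(C)C | target

**Totals**
Total step count: 8.
Longest linear sequence: 7 steps (1 → 3 → 4 → 13 → 14 → 16 → 18 → 19; steps 1, 2, 4, 5, 6, 7, 8).

**Three steps most likely to fail**

Step 4. The β-methyl-γ-alkoxyallylborane is less precedented than the parent Brown reagent, and the aldehyde is di-ortho-substituted, so reagent generation or enantioselectivity may fall short. The fallback sets out from aldehyde 4 and replaces the allylation by a catalytic asymmetric nitroaldol addition of 2-methyl-1-nitropropane (Cu(OAc)2, chiral bis(oxazoline), EtOH). This gives the nitro alcohol 8-[(1R)-1-hydroxy-3-methyl-2-nitrobutyl]-7-methoxy-2H-chromen-2-one F1, whose C2' epimers are both usable. A reductive Nef reaction (aq. TiCl3, NH4OAc, THF) turns CH–NO2 into C=O and gives the acyloin 8-[(1R)-1-hydroxy-3-methyl-2-oxobutyl]-7-methoxy-2H-chromen-2-one F2. Acylation of this with 15 (pyridine, CH2Cl2, 0 °C) comes back to the route at the target 19.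

Step 5. The hydrogenation may be slow at the α-branched isopropenyl group or may touch the coumarin C3=C4 bond. The fallback sets out from 13 and avoids hydrogenation altogether. Acylation with 15 (pyridine, DMAP) gives (1R,2R)-1-(7-methoxy-2-oxo-2H-chromen-8-yl)-2-(methoxymethoxy)-3-methylbut-3-en-1-yl 3-methylbut-2-enoate F3. Me2BBr at −78 °C then leads, by way of the non-isolated (1R,2R)-2-(bromomethoxy)-1-(7-methoxy-2-oxo-2H-chromen-8-yl)-3-methylbut-3-en-1-yl 3-methylbut-2-enoate F4 and bicarbonate work-up, to the allylic alcohol (1R,2R)-2-hydroxy-1-(7-methoxy-2-oxo-2H-chromen-8-yl)-3-methylbut-3-en-1-yl 3-methylbut-2-enoate F5. A ruthenium hydride-catalysed redox isomerisation of this allylic alcohol (RuHCl(CO)(PPh3)3, toluene, 80 °C) converts the CH(OH)–C(Me)=CH2 unit directly into the isopropyl ketone. It thus comes back to the route at the target 19 without steps 5 and 8.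

Step 6. The C1' hydroxyl is flanked by a 2,6-disubstituted aryl ring and a branched carbon, and senecioyl chloride can deconjugate through its vinylketene. The fallback sets out from 14 and builds the unsaturated ester in place. DCC/DMAP coupling with diethylphosphonoacetic acid, a small and very reactive acyl donor, gives (1R,2R)-1-(7-methoxy-2-oxo-2H-chromen-8-yl)-2-(methoxymethoxy)-3-methylbutyl 2-(diethoxyphosphoryl)acetate F6. A Horner–Wadsworth–Emmons olefination with acetone (LiCl, DBU, acetone–MeCN, rt) then installs the 3-methylbut-2-enoate and comes back to the route at 16.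

**Further compounds**
F1 | step 4 | 8-[(1R)-1-hydroxy-3-methyl-2-nitrobutyl]-7-methoxy-2H-chromen-2-one (C2' epimers) | COc1ccc2ccc(=O)oc2c1[C@@H](O)C(C(C)C)[N+](=O)[O-]
F2 | step 4 | 8-[(1R)-1-hydroxy-3-methyl-2-oxobutyl]-7-methoxy-2H-chromen-2-one | COc1ccc2ccc(=O)oc2c1[C@@H](O)C(=O)C(C)C
F3 | step 5 | (1R,2R)-1-(7-methoxy-2-oxo-2H-chromen-8-yl)-2-(methoxymethoxy)-3-methylbut-3-en-1-yl 3-methylbut-2-enoate | COc1ccc2ccc(=O)oc2c1[C@@H](OC(=O)C=C(C)C)[C@H](OCOC)C(C)=C
F4 | step 5 | (1R,2R)-2-(bromomethoxy)-1-(7-methoxy-2-oxo-2H-chromen-8-yl)-3-methylbut-3-en-1-yl 3-methylbut-2-enoate | COc1ccc2ccc(=O)oc2c1[C@@H](OC(=O)C=C(C)C)[C@H](OCBr)C(C)=C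
F5 | step 5 | (1R,2R)-2-hydroxy-1-(7-methoxy-2-oxo-2H-chromen-8-yl)-3-methylbut-3-en-1-yl 3-methylbut-2-enoate | COc1ccc2ccc(=O)oc2c1[C@@H](OC(=O)C=C(C)C)[C@H](O)C(C)=C
F6 | step 6 | (1R,2R)-1-(7-methoxy-2-oxo-2H-chromen-8-yl)-2-(methoxymethoxy)-3-methylbutyl 2-(diethoxyphosphoryl)acetate | COc1ccc2ccc(=O)oc2c1[C@@H](OC(=O)CP(=O)(OCC)OCC)[C@H](OCOC)C(C)C
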